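All runs stem from a simulated flask with constants of no real substance; the scatter is artificial.

**The question.** You ask which flask, amber or red, ends ahead in double product after 2.5 d, and how far.

| flask | solid substrate | coupling partner | temperature | remark | time |
|---|---|---|---|---|---|
| west | 0.28 M | 0.95 equiv | 24 °C | run made earlier |  |
| south | 0.44 M | 0.95 equiv | 32 °C | run made earlier |  |
| amber | 0.20 M | 0.950 equiv | 20 °C |  | 2.5 d |
| red | 0.20 M | 0.950 equiv | 35 °C |  | 2.5 d |

| run | time / h | double product / % |
|---|---|---|
| west | 2.50 | 1 |
| west | 8.00 | 0 |
| west | 12.0 | 4 |
| west | 20.0 | 11 |
| west | 30.0 | 13 |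
| west | 40.0 | 16 |
| south | 1.33 | 0 |
| south | 4.00 | 2 |
| south | 6.00 | 4 |
| south | 12.0 | 4 |
| south | 15.0 | 7 |
| south | 20.0 | 10 |

(readings scatter by 1.5 percentage points)

* which flask leads in amount of double product, in percent of the solid substrate charged ("all alike" within 1.5 percentage points) (amber / red / all alike)
* how much double product is there at the end, in percent of the solid substrate charged: amber
* how much double product is there at the end, in percent of the solid substrate charged: red

- as a solid, counted per litre of solution: solid substrate
- at the start none of the solid substrate is in solution
- what has only dissolved of solid substrate counts as not reacted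

**Partner ceiling.** My reckoning starts from the budget, so follow the partner in your run. Each double product takes two coupling partners, so for this product the partner is the limiting reagent. With 0.950 equiv charged, both flasks get 47.5%. Call this the partner ceiling: half the partner equivalents charged, as percent of the solid substrate. Any partner spent elsewhere comes off it. West reached 16% at 40.0 h and south 10% at 20.0 h, both well below the ceiling, so these readings have not tested it. I therefore commit to a bound and no ranking.

**The forecast.** It gives 16% for amber and 30% for red, with red ahead; of red it says that, with partner being used up, “it slows to about 30 %”. Both numbers sit under my ceiling, but unlike mine they name a winner.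

**The flask.** The lead goes to amber, 16.2% against 13.0% in red. At 1.25 d red was still ahead, 12.9% against 9.55%, with 2.73% of its partner left against 49.3% in amber. Amber's partner has a half-life of 11 d by decomposition, longer than the run. By the end amber holds 0.0164 M of decomposed reagent and red 0.0481 M, which lowers the ceiling to 43.4% and 35.5%, and each flask's double product stands below its lowered ceiling.

    solid substrate ⇌ starting material, rate k1*(cs1 - [starting material]) while solid is left; crystals form when [starting material] > cs1 (solubility = 0.180 M, k = 0.0567 h⁻¹)
    coupling partner + double product → tris adduct (k = 0.582 L mol⁻¹ h⁻¹, Ea = 76.0 kJ mol⁻¹)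
    double product ⇌ isomer of the product (K = 0.382, k = 0.0663 h⁻¹, Ea = 103 kJ mol⁻¹, ΔH = −20.0 kJ mol⁻¹)
    starting material + coupling partner → first product (k = 0.843 L mol⁻¹ h⁻¹, Ea = 78.0 kJ mol⁻¹)
    coupling partner + first product → double product (k = 1.68 L mol⁻¹ h⁻¹, Ea = 74.0 kJ mol⁻¹)
    coupling partner + tris adduct → tetra adduct (k = 0.0811 L mol⁻¹ h⁻¹, Ea = 61.0 kJ mol⁻¹)
    coupling partner → decomposed reagent (k = 0.0212 h⁻¹, Ea = 103 kJ mol⁻¹)
    (constants at 35 °C)

**The neighbour.** For a neighbour flask, like amber but with 0.240 equiv of partner, the ceiling falls to 12.0%. That flask gives 2.32% double product, with 11.8% as first product.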